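The route rests on a [3+2] disconnection of each 1,2,2-trimethylcyclopentane ring across C2–C3 and C4–C5. The key step exploits the gem-dimethyl carbon C2 that flanks the aryl-bearing quaternary stereocentre C1: hydrogen-atom transfer to an isopropenyl group unveils C2 as a tertiary radical that adds to acrolein (C3–C4), and the derived enolate closes onto an aldehyde carbon (C5), joining both bonds in one operation. Its precursor is the open-chain (S)-2-aryl-2,3-dimethylbut-3-enal, whose stereocentre comes from a stereospecific lithiation–borylation. The monomeric phenol is then self-coupled through its p-quinone methide equivalent and demethylated.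

Key step: step 7

Remark: the cyclopentane is numbered C1 (aryl-bearing quaternary carbon), C2 (CMe2), C3, C4, C5 (CH2, C5 bonded to C1); Ar = 2-(benzyloxy)-3-methoxy-5-methylphenyl; both stereocentres of the target are (S); compounds 1, 6 and 13 are assumed to be purchased.

Step 1
Reactants: 1 2-methoxy-4-methylphenol (creosol)
Product: 2 1-(2-hydroxy-3-methoxy-5-methylphenyl)ethan-1-one
Conditions: Ac2O, BF3·OEt2, 90 °C; then H2O/MeOH, 60 °C
Reagents that add atoms: acetic anhydride, CC(=O)OC(C)=O
Why: O-acetylation followed by Fries rearrangement should place the acetyl group at the only free position ortho to the phenol (para is blocked by methyl), the difluoroboron chelate of the o-hydroxy ketone acting as thermodynamic sink.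

Step 2
Reactants: 2 1-(2-hydroxy-3-methoxy-5-methylphenyl)ethan-1-one
Product: 3 1-[2-(benzyloxy)-3-methoxy-5-methylphenyl]ethan-1-one
Conditions: BnBr, K2CO3, DMF, 60 °C
Reagents that add atoms: benzyl bromide, BrCc1ccccc1
Why: Williamson etherification (SN2 of the phenoxide on benzyl bromide) masks the phenol as a benzyl ether that should survive the organolithium, oxidation, radical and rhodium steps and is removed later by hydrogenolysis.

Step 3
Reactants: 3 1-[2-(benzyloxy)-3-methoxy-5-methylphenyl]ethan-1-one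
Product: 4 (1R)-1-[2-(benzyloxy)-3-methoxy-5-methylphenyl]ethan-1-ol
Conditions: RuCl(p-cymene)[(R,R)-TsDPEN] (1 mol%), HCO2H/Et3N (5:2), 30 °C
Reagents that add atoms: none
Why: Noyori asymmetric transfer hydrogenation of the aryl methyl ketone should set the (R)-carbinol centre through the CH/π-organised six-membered hydride-transfer transition state imposed by the (R,R)-diamine ligand.

Step 4
Reactants: 4 (1R)-1-[2-(benzyloxy)-3-methoxy-5-methylphenyl]ethan-1-ol
Product: 5 (1R)-1-[2-(benzyloxy)-3-methoxy-5-methylphenyl]ethyl N,N-diisopropylcarbamate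
Conditions: i-Pr2NCOCl, Et3N, MeCN, reflux
Reagents that add atoms: N,N-diisopropylcarbamoyl chloride, CC(C)N(C(C)C)C(Cl)=O
Why: O-carbamoylation (acyl substitution at the carbamoyl chloride) leaves the C–O stereocentre untouched, so (R) is kept while the directing and leaving group for the next step is installed.

Step 5
Reactants: 5 (1R)-1-[2-(benzyloxy)-3-methoxy-5-methylphenyl]ethyl N,N-diisopropylcarbamate; 6 4,4,5,5-tetramethyl-2-(prop-1-en-2-yl)-1,3,2-dioxaborolane (pinacol isopropenylboronate)
Product: 9 2-{(2R)-2-[2-(benzyloxy)-3-methoxy-5-methylphenyl]-3-methylbut-3-en-2-yl}-4,4,5,5-tetramethyl-1,3,2-dioxaborolane, via α-lithio carbamate 7 (not isolated), via lithium boronate complex 8 (not isolated)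
Conditions: s-BuLi, Et2O, −78 °C; then 6; then MgBr2·OEt2, MeOH, −78 °C → rt
Reagents that add atoms: none
Why: Lithiation–borylation (carbamate-directed benzylic lithiation with retention, borylation with retention, then stereoinvertive 1,2-metallate shift of the isopropenyl group with loss of carbamate) should give the (R)-tertiary boronic ester, the quaternary centre being set stereospecifically from the (R)-carbinol centre of 5.

Step 6
Reactants: 9 2-{(2R)-2-[2-(benzyloxy)-3-methoxy-5-methylphenyl]-3-methylbut-3-en-2-yl}-4,4,5,5-tetramethyl-1,3,2-dioxaborolane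
Product: 12 (2S)-2-[2-(benzyloxy)-3-methoxy-5-methylphenyl]-2,3-dimethylbut-3-enal, via lithium dichloromethylborate complex 10 (not isolated), via α-chloro boronic ester 11 (not isolated)
Conditions: CH2Cl2, n-BuLi, THF, −100 °C; then 9; ZnCl2, −100 °C → rt; then H2O2, pH 8 phosphate buffer, rt
Reagents that add atoms: dichloromethane, ClCCl; hydrogen peroxide, OO
Why: Matteson homologation with (dichloromethyl)lithium inserts a CHCl unit into the C–B bond with retention at the migrating quaternary carbon, and oxidation of the α-chloro boronic ester unveils the aldehyde, so the stereocentre is carried over unchanged (its descriptor becomes S only through the change in priorities).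

Step 7
Reactants: 12 (2S)-2-[2-(benzyloxy)-3-methoxy-5-methylphenyl]-2,3-dimethylbut-3-enal; 13 prop-2-enal (acrolein)
Product: 15 (3S)-3-[2-(benzyloxy)-3-methoxy-5-methylphenyl]-3,4,4-trimethylcyclopent-1-ene-1-carbaldehyde, via β-hydroxy aldehyde 14 (not isolated)
Conditions: Fe(acac)3 (30 mol%), PhSiH3, 13 (excess, slow addition), EtOH/(CH2OH)2, 0 °C → rt; aqueous work-up, crude, then MsCl, Et3N, CH2Cl2, 0 °C → rt
Reagents that add atoms: none
Why: Fe(acac)3 and PhSiH3 generate an iron hydride that transfers a hydrogen atom to the CH2 terminus of the isopropenyl group (Markovnikov MHAT), so the future C2 becomes a gem-dimethyl tertiary radical that adds to the β-carbon of acrolein (Giese addition, C2–C3 bond); the α-formyl radical is reduced by divalent iron to an iron enolate that attacks the neopentyl aldehyde (aldol, C4–C5 bond), and mesylation with E1cB elimination of crude 14 gives enal 15. The closest known reaction type is the MHAT-initiated radical–polar crossover annulation (Giese addition followed by intramolecular aldol) of alkenyl carbonyl compounds with enals. The cyclopentane closes in the polar step as a 5-(enolexo)-exo-trig aldol, the radical C–C bond formation being intermolecular. The quaternary stereocentre C1 has no α-hydrogen and no bond to it is made or broken, so its (S) configuration is carried over from 12; the two new stereocentres of 14 (ring C4 and C5) form without control and are erased by the elimination and by steps 8 and 9. The step needs MHAT at the 1,1-disubstituted alkene rather than carbonyl reduction, Giese capture faster than 1,2-formyl or 1,2-aryl shift of the β-formyl tertiary radical, and aldol faster than enolate protonation; the first is inherent to iron hydride chemistry, the second is served by the polarity match of a nucleophilic tertiary radical with excess acrolein at high concentration, and the third by the two flanking quaternary carbons (gem-dialkyl effect), which hold the enolate next to a non-enolisable aldehyde.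

Step 8
Reactants: 15 (3S)-3-[2-(benzyloxy)-3-methoxy-5-methylphenyl]-3,4,4-trimethylcyclopent-1-ene-1-carbaldehyde
Product: 16 2-(benzyloxy)-1-methoxy-5-methyl-3-[(1S)-1,5,5-trimethylcyclopent-2-en-1-yl]benzene
Conditions: [Rh(dppp)2]Cl (5 mol%), xylene, 140 °C
Reagents that add atoms: none
Why: Tsuji–Wilkinson decarbonylation (formyl C–H oxidative addition to monovalent rhodium, CO de-insertion, C–H reductive elimination) should remove the one-carbon activating group from the sp2 carbon C4 without touching the quaternary centre.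

Step 9
Reactants: 16 2-(benzyloxy)-1-methoxy-5-methyl-3-[(1S)-1,5,5-trimethylcyclopent-2-en-1-yl]benzene
Product: 17 2-methoxy-4-methyl-6-[(1S)-1,2,2-trimethylcyclopentyl]phenol
Conditions: H2 (1 atm), Pd/C, EtOAc/EtOH, rt
Reagents that add atoms: none
Why: Heterogeneous hydrogenation should saturate the C4–C5 alkene and hydrogenolyse the benzyl ether in the same operation, releasing the hindered phenol while the (S) quaternary centre stays untouched.

Step 10
Reactants: 17 2-methoxy-4-methyl-6-[(1S)-1,2,2-trimethylcyclopentyl]phenol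
Product: 18 2-methoxy-4-(methoxymethyl)-6-[(1S)-1,2,2-trimethylcyclopentyl]phenol
Conditions: DDQ (1.05 equiv), MeOH, 0 °C → rt
Reagents that add atoms: methanol, CO
Why: DDQ dehydrogenation of the 2,6-disubstituted p-cresol unit should give its p-quinone methide, which methanol traps by 1,6-addition to give the benzylic methyl ether as a stable quinone methide precursor.

Step 11
Reactants: 18 2-methoxy-4-(methoxymethyl)-6-[(1S)-1,2,2-trimethylcyclopentyl]phenol; 17 2-methoxy-4-methyl-6-[(1S)-1,2,2-trimethylcyclopentyl]phenol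
Product: 19 3-({4-hydroxy-3-methoxy-5-[(1S)-1,2,2-trimethylcyclopentyl]phenyl}methyl)-2-methoxy-4-methyl-6-[(1S)-1,2,2-trimethylcyclopentyl]phenol
Conditions: 17 (3 equiv), p-TsOH·H2O (10 mol%), (CF3)2CHOH, rt
Reagents that add atoms: none
Why: Acid ionisation of the p-hydroxybenzyl ether to the p-quinone methide (p-hydroxybenzyl cation) and Friedel–Crafts alkylation by 17 should occur at its only unhindered ring CH (ortho to OMe, between OMe and methyl), the other CH being shielded by the quaternary cyclopentyl group and the methyl group.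

Step 12
Reactants: 19 3-({4-hydroxy-3-methoxy-5-[(1S)-1,2,2-trimethylcyclopentyl]phenyl}methyl)-2-methoxy-4-methyl-6-[(1S)-1,2,2-trimethylcyclopentyl]phenol
Product: 20 3-({3,4-dihydroxy-5-[(1S)-1,2,2-trimethylcyclopentyl]phenyl}methyl)-4-methyl-6-[(1S)-1,2,2-trimethylcyclopentyl]benzene-1,2-diol
Conditions: BBr3, CH2Cl2, −78 °C → rt; then H2O
Reagents that add atoms: none
Why: BBr3 ether cleavage (SN2 demethylation of the boron-complexed aryl methyl ethers) should free both catechols without affecting the diarylmethane or the quaternary stereocentres.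

Compound list
1 | 2-methoxy-4-methylphenol (creosol) | Cc1ccc(O)c(OC)c1 | starting material
2 | 1-(2-hydroxy-3-methoxy-5-methylphenyl)ethan-1-one | CC(=O)c1cc(C)cc(OC)c1O | intermediate
3 | 1-[2-(benzyloxy)-3-methoxy-5-methylphenyl]ethan-1-one | CC(=O)c1cc(C)cc(OC)c1OCc1ccccc1 | intermediate
4 | (1R)-1-[2-(benzyloxy)-3-methoxy-5-methylphenyl]ethan-1-ol | C[C@@H](O)c1cc(C)cc(OC)c1OCc1ccccc1 | intermediate
5 | (1R)-1-[2-(benzyloxy)-3-methoxy-5-methylphenyl]ethyl N,N-diisopropylcarbamate | C[C@@H](OC(=O)N(C(C)C)C(C)C)c1cc(C)cc(OC)c1OCc1ccccc1 | intermediate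
6 | 4,4,5,5-tetramethyl-2-(prop-1-en-2-yl)-1,3,2-dioxaborolane (pinacol isopropenylboronate) | CC(=C)B1OC(C)(C)C(C)(C)O1 | starting material
7 | (1R)-1-[2-(benzyloxy)-3-methoxy-5-methylphenyl]-1-lithioethyl N,N-diisopropylcarbamate | C[C@@]([Li])(OC(=O)N(C(C)C)C(C)C)c1cc(C)cc(OC)c1OCc1ccccc1 | intermediate
8 | lithium boronate complex of 7 with 6 (boron carries the carbamoyloxy-substituted benzylic carbon, isopropenyl and pinacolato) | [Li+].C[C@@]([B-]1(C(C)=C)OC(C)(C)C(C)(C)O1)(OC(=O)N(C(C)C)C(C)C)c1cc(C)cc(OC)c1OCc1ccccc1 | intermediate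
9 | 2-{(2R)-2-[2-(benzyloxy)-3-methoxy-5-methylphenyl]-3-methylbut-3-en-2-yl}-4,4,5,5-tetramethyl-1,3,2-dioxaborolane | C[C@@](c1cc(C)cc(OC)c1OCc1ccccc1)(C(C)=C)B1OC(C)(C)C(C)(C)O1 | intermediate
10 | lithium (dichloromethyl)borate complex of 9 | [Li+].C[C@@](c1cc(C)cc(OC)c1OCc1ccccc1)(C(C)=C)[B-]1(C(Cl)Cl)OC(C)(C)C(C)(C)O1 | intermediate
11 | 2-{(2S)-2-[2-(benzyloxy)-3-methoxy-5-methylphenyl]-1-chloro-2,3-dimethylbut-3-en-1-yl}-4,4,5,5-tetramethyl-1,3,2-dioxaborolane (both epimers at the CHCl carbon) | C[C@@](c1cc(C)cc(OC)c1OCc1ccccc1)(C(C)=C)C(Cl)B1OC(C)(C)C(C)(C)O1 | intermediate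
12 | (2S)-2-[2-(benzyloxy)-3-methoxy-5-methylphenyl]-2,3-dimethylbut-3-enal | C[C@@](c1cc(C)cc(OC)c1OCc1ccccc1)(C(C)=C)C=O | intermediate
13 | prop-2-enal (acrolein) | C=CC=O | starting material
14 | (3S)-3-[2-(benzyloxy)-3-methoxy-5-methylphenyl]-2-hydroxy-3,4,4-trimethylcyclopentane-1-carbaldehyde (diastereomer mixture at C1 and C2) | C[C@]1(c2cc(C)cc(OC)c2OCc2ccccc2)C(O)C(C=O)CC1(C)C | intermediate
15 | (3S)-3-[2-(benzyloxy)-3-methoxy-5-methylphenyl]-3,4,4-trimethylcyclopent-1-ene-1-carbaldehyde | C[C@]1(c2cc(C)cc(OC)c2OCc2ccccc2)C=C(C=O)CC1(C)C | intermediate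
16 | 2-(benzyloxy)-1-methoxy-5-methyl-3-[(1S)-1,5,5-trimethylcyclopent-2-en-1-yl]benzene | C[C@]1(c2cc(C)cc(OC)c2OCc2ccccc2)C=CCC1(C)C | intermediate
17 | 2-methoxy-4-methyl-6-[(1S)-1,2,2-trimethylcyclopentyl]phenol | Cc1cc(OC)c(O)c(c1)[C@@]1(C)CCCC1(C)C | intermediate
18 | 2-methoxy-4-(methoxymethyl)-6-[(1S)-1,2,2-trimethylcyclopentyl]phenol | COCc1cc(OC)c(O)c(c1)[C@@]1(C)CCCC1(C)C | intermediate
19 | 3-({4-hydroxy-3-methoxy-5-[(1S)-1,2,2-trimethylcyclopentyl]phenyl}methyl)-2-methoxy-4-methyl-6-[(1S)-1,2,2-trimethylcyclopentyl]phenol | Cc1cc([C@@]2(C)CCCC2(C)C)c(O)c(OC)c1Cc1cc(OC)c(O)c([C@@]2(C)CCCC2(C)C)c1 | intermediate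
20 | 3-({3,4-dihydroxy-5-[(1S)-1,2,2-trimethylcyclopentyl]phenyl}methyl)-4-methyl-6-[(1S)-1,2,2-trimethylcyclopentyl]benzene-1,2-diol | Cc1cc([C@@]2(C)CCCC2(C)C)c(O)c(O)c1Cc1cc(O)c(O)c([C@@]2(C)CCCC2(C)C)c1 | target

Total step count: 12. Longest linear sequence: 12 steps (1 → 20; phenol 17 enters step 11 twice, once directly and once as 18).

Steps most likely to fail

Step 7. The β-formyl tertiary radical may undergo 1,2-formyl (or 1,2-aryl) migration before it is captured by acrolein. The iron enolate may also be protonated before the aldol closure, leaving an open-chain Giese adduct, and acrolein may be consumed by conjugate reduction or oligomerisation. The fallback sets out from 12, comes back at 17, and builds the ring stepwise at the ester oxidation level, where the radical carries no migrating formyl group. Pinnick oxidation (NaClO2, NaH2PO4, 2-methylbut-2-ene) should give the butenoic acid F1, and esterification (TMSCHN2, MeOH) the methyl ester F2. MHAT Giese coupling with methyl acrylate (Fe(acac)3, PhSiH3, EtOH/(CH2OH)2, 60 °C) should then give the adipate diester F3. Dieckmann condensation (t-BuOK, THF), which can enolise only at the distal ester, should close the ring to the β-keto ester F4. Krapcho dealkoxycarbonylation (LiCl, wet DMSO, 150 °C) should give the cyclopentanone F5, and Wolff–Kishner reduction (N2H4·H2O, KOH, diethylene glycol, 200 °C) the benzyl-protected cyclopentane F6. Hydrogenolysis (H2, Pd/C) then returns to 17.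

Step 5. Reversible formation of the boronate complex with the ortho-alkoxy aryl carbamate may erode enantiopurity, the 1,2-shift of the alkenyl group may be slow, and the benzyl ether may be lithiated competitively. The fallback sets out from ketone 3, comes back at 12 and also bypasses step 6. Addition of vinylmagnesium bromide should give the tertiary allylic alcohol F7, and dehydration (MsCl, Et3N) the 2-aryl-buta-1,3-diene F8. Iridium-catalysed hydrohydroxymethylation with methanol ([Ir(cod)Cl]2 with the PhanePhos enantiomer that delivers the S product) should create the quaternary centre in the neopentyl alcohol F9. Silylation (TBSCl, imidazole) gives the silyl ether F10, Tsuji–Wacker oxidation (PdCl2, CuCl, O2, DMF/H2O) the methyl ketone F11, and Wittig methylenation (Ph3P=CH2) the isopropenyl silyl ether F12. Desilylation (TBAF) gives the alcohol F13, and Dess–Martin oxidation returns to 12.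

Step 11. The benzylic cation from 18 may be captured by 18 itself or by product 19, giving oligomers, and substitution at the hindered ring position or ipso attack with loss of the tertiary alkyl group may compete. The fallback sets out from 17 and 18, comes back at 20 and joins the two rings through an aryllithium and an aldehyde, so that the position of the link is fixed before coupling. O-methylation of 17 (MeI, K2CO3, acetone) should give the dimethyl ether F14, and bromination (NBS, MeCN, 0 °C) the aryl bromide F15. Further oxidation of 18 (DDQ, aqueous dioxane) should give the 4-hydroxybenzaldehyde F16, which is O-methylated to the dimethoxybenzaldehyde F17. Bromine–lithium exchange of F15 (n-BuLi, THF, −78 °C) and addition to F17 should give the diarylmethanol F18. Ionic hydrogenation (Et3SiH, CF3CO2H, CH2Cl2) gives the tetramethyl ether F19, and BBr3 then gives 20.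

Further compounds
F1 | step 7 | (2S)-2-[2-(benzyloxy)-3-methoxy-5-methylphenyl]-2,3-dimethylbut-3-enoic acid | C[C@@](c1cc(C)cc(OC)c1OCc1ccccc1)(C(C)=C)C(=O)O
F2 | step 7 | methyl (2S)-2-[2-(benzyloxy)-3-methoxy-5-methylphenyl]-2,3-dimethylbut-3-enoate | C[C@@](c1cc(C)cc(OC)c1OCc1ccccc1)(C(C)=C)C(=O)OC
F3 | step 7 | dimethyl (2S)-2-[2-(benzyloxy)-3-methoxy-5-methylphenyl]-2,3,3-trimethylhexanedioate | C[C@@](c1cc(C)cc(OC)c1OCc1ccccc1)(C(C)(C)CCC(=O)OC)C(=O)OC
F4 | step 7 | methyl (3S)-3-[2-(benzyloxy)-3-methoxy-5-methylphenyl]-3,4,4-trimethyl-2-oxocyclopentane-1-carboxylate (epimers at C1) | C[C@]1(c2cc(C)cc(OC)c2OCc2ccccc2)C(=O)C(C(=O)OC)CC1(C)C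
F5 | step 7 | (2S)-2-[2-(benzyloxy)-3-methoxy-5-methylphenyl]-2,3,3-trimethylcyclopentan-1-one | C[C@]1(c2cc(C)cc(OC)c2OCc2ccccc2)C(=O)CCC1(C)C
F6 | step 7 | 2-(benzyloxy)-1-methoxy-5-methyl-3-[(1S)-1,2,2-trimethylcyclopentyl]benzene | C[C@]1(c2cc(C)cc(OC)c2OCc2ccccc2)CCCC1(C)C
F7 | step 5 | 2-[2-(benzyloxy)-3-methoxy-5-methylphenyl]but-3-en-2-ol (racemic) | CC(O)(C=C)c1cc(C)cc(OC)c1OCc1ccccc1
F8 | step 5 | 2-(benzyloxy)-3-(buta-1,3-dien-2-yl)-1-methoxy-5-methylbenzene | C=CC(=C)c1cc(C)cc(OC)c1OCc1ccccc1
F9 | step 5 | (2S)-2-[2-(benzyloxy)-3-methoxy-5-methylphenyl]-2-methylbut-3-en-1-ol | C[C@@](c1cc(C)cc(OC)c1OCc1ccccc1)(C=C)CO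
F10 | step 5 | {[(2S)-2-[2-(benzyloxy)-3-methoxy-5-methylphenyl]-2-methylbut-3-en-1-yl]oxy}(tert-butyl)dimethylsilane | C[C@@](c1cc(C)cc(OC)c1OCc1ccccc1)(C=C)CO[Si](C)(C)C(C)(C)C
F11 | step 5 | (3S)-3-[2-(benzyloxy)-3-methoxy-5-methylphenyl]-4-[(tert-butyldimethylsilyl)oxy]-3-methylbutan-2-one | C[C@@](c1cc(C)cc(OC)c1OCc1ccccc1)(C(C)=O)CO[Si](C)(C)C(C)(C)C
F12 | step 5 | {[(2S)-2-[2-(benzyloxy)-3-methoxy-5-methylphenyl]-2,3-dimethylbut-3-en-1-yl]oxy}(tert-butyl)dimethylsilane | C[C@@](c1cc(C)cc(OC)c1OCc1ccccc1)(C(C)=C)CO[Si](C)(C)C(C)(C)C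
F13 | step 5 | (2S)-2-[2-(benzyloxy)-3-methoxy-5-methylphenyl]-2,3-dimethylbut-3-en-1-ol | C[C@@](c1cc(C)cc(OC)c1OCc1ccccc1)(C(C)=C)CO
F14 | step 11 | 1,2-dimethoxy-5-methyl-3-[(1S)-1,2,2-trimethylcyclopentyl]benzene | Cc1cc(OC)c(OC)c(c1)[C@@]1(C)CCCC1(C)C
F15 | step 11 | 2-bromo-3,4-dimethoxy-1-methyl-5-[(1S)-1,2,2-trimethylcyclopentyl]benzene | Cc1cc([C@@]2(C)CCCC2(C)C)c(OC)c(OC)c1Br
F16 | step 11 | 4-hydroxy-3-methoxy-5-[(1S)-1,2,2-trimethylcyclopentyl]benzaldehyde | O=Cc1cc(OC)c(O)c(c1)[C@@]1(C)CCCC1(C)C
F17 | step 11 | 3,4-dimethoxy-5-[(1S)-1,2,2-trimethylcyclopentyl]benzaldehyde | O=Cc1cc(OC)c(OC)c(c1)[C@@]1(C)CCCC1(C)C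
F18 | step 11 | {2,3-dimethoxy-6-methyl-4-[(1S)-1,2,2-trimethylcyclopentyl]phenyl}{3,4-dimethoxy-5-[(1S)-1,2,2-trimethylcyclopentyl]phenyl}methanol (both carbinol epimers) | Cc1cc([C@@]2(C)CCCC2(C)C)c(OC)c(OC)c1C(O)c1cc(OC)c(OC)c([C@@]2(C)CCCC2(C)C)c1
F19 | step 11 | 2-({3,4-dimethoxy-5-[(1S)-1,2,2-trimethylcyclopentyl]phenyl}methyl)-3,4-dimethoxy-1-methyl-5-[(1S)-1,2,2-trimethylcyclopentyl]benzene (tetra-O-methyl ether of 20) | Cc1cc([C@@]2(C)CCCC2(C)C)c(OC)c(OC)c1Cc1cc(OC)c(OC)c([C@@]2(C)CCCC2(C)C)c1
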